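Numbering: ring A is the benzene ring and ring B the dihydrofuran (benzofuran numbering O1, C2, C3, C3a, C4-C7, C7a); ring C is the pyrone (primed numbers O1'-C6').
Cuts, in retrosynthetic order: the isopropenyl C=C (back to a tertiary carbinol on C2); O1-C2 of ring B; C5-CH2 and CH2-C3' of the bridge; C3a-C3 (prenyl) and C7-C(=O) (acyl) on ring A; C4'-C5' and O1'-C2' of ring C.
Enabling feature: O1, C2, C3 and the three-carbon branch on C2 are a prenyl chain on C3a with an oxidised double bond and its inner alkene carbon (C2) bound to the C7a oxygen. The chain lies between the oxygens on C4 and C7a, and only the C7a oxygen is in ring B, so ring B maps onto an ortho-prenylphenol.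
Forward: ring A is bought as phloroglucinol, then C-acylated and C-prenylated. Ring C is built from pentan-3-one and malonyl dichloride, and one CH2 joins C5 to C3'. Ring B closes last, by P450 epoxidation and phenol opening on the unprotected molecule. Acetylation, dehydration and deacetylation then turn the carbinol into the isopropenyl group.
Stereochemistry: the side-chain (S) centre is bought with (S)-2-methylbutanoic acid. C2 (S) comes from the enzyme, which epoxidises one alkene face to the (R)-epoxide and lets the phenoxide open it with inversion.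

Key step: step 7

Assumption: a P450 variant that accepts the fully assembled prenylated precursor can be found by screening marmesin-synthase homologues and by directed evolution. This is treated as catalyst development and is not counted as a step.

Step 1
Reactants: 1 (S)-2-methylbutanoic acid
Product: 2 (S)-2-methylbutanoyl chloride
Conditions: (COCl)2 (1.2 equiv), DMF (cat.), CH2Cl2, 0 °C to rt; distillation
Reagents that add atoms: oxalyl chloride, O=C(Cl)C(=O)Cl
Why: Acid chloride formation through the chloroiminium species from DMF needs no base and no heat, so neither a ketene nor an enol pathway is open and the (S) centre should be carried over unchanged.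

Step 2
Reactants: 2 (S)-2-methylbutanoyl chloride, 3 phloroglucinol (benzene-1,3,5-triol)
Product: 4 (S)-2-methyl-1-(2,4,6-trihydroxyphenyl)butan-1-one
Conditions: AlCl3 (4 equiv), CH2Cl2/PhNO2, 0 to 40 °C; then ice/aq. HCl
Reagents that add atoms: none
Why: Friedel-Crafts C-acylation of the very electron-rich triol should stop after one acyl group because the aluminium-chelated aryl ketone is deactivated, the three ring positions of 3 are equivalent, and the moderate temperature together with the poorly enolisable chelated ketone should protect the alpha centre, whose integrity is to be checked by chiral HPLC at this stage.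

Step 3
Reactants: 4 (S)-2-methyl-1-(2,4,6-trihydroxyphenyl)butan-1-one, 5 prenyl bromide (1-bromo-3-methylbut-2-ene)
Product: 6 (S)-2-methyl-1-[2,4,6-trihydroxy-3-(3-methylbut-2-en-1-yl)phenyl]butan-1-one
Conditions: KOH (1.1 equiv), H2O, 5 (0.9 equiv), 0 °C to rt
Reagents that add atoms: none
Why: C-alkylation of the ambident phloroglucinolate in water, where hydrogen bonding shields the oxygens, is the standard entry to C-prenyl acylphloroglucinols; the two free ring carbons of 4 are equivalent so only one mono-prenyl isomer can form, and a slight deficit of 5 holds back double prenylation.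

Step 4
Reactants: 7 pentan-3-one
Product: 8 3-(trimethylsilyloxy)pent-2-ene (E/Z mixture)
Conditions: TMSCl, Et3N, DMF, 90 °C
Reagents that add atoms: chlorotrimethylsilane, C[Si](C)(C)Cl
Why: Silyl enol ether formation under amine conditions is routine, the ketone is symmetrical so there is no regiochemical issue, and the alkene geometry is erased in the next step.

Step 5
Reactants: 8 3-(trimethylsilyloxy)pent-2-ene, 9 malonyl dichloride
Product: 11 6-ethyl-4-hydroxy-5-methyl-2H-pyran-2-one, via diketo acid chloride 10 (not isolated)
Conditions: Et2O, -78 °C to rt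
Reagents that add atoms: none
Why: In this pyrone synthesis from an enol silane and malonyl dichloride (Effenberger type) C-acylation at the nucleophilic carbon gives 10, whose enol oxygen closes on the second acid chloride (6-exo-trig) and tautomerises to the 4-hydroxy-2-pyrone, which places ethyl on C6' and methyl on C5'.

Step 6
Reactants: 11 6-ethyl-4-hydroxy-5-methyl-2H-pyran-2-one, 6 (S)-2-methyl-1-[2,4,6-trihydroxy-3-(3-methylbut-2-en-1-yl)phenyl]butan-1-one
Product: 14 6-ethyl-4-hydroxy-5-methyl-3-({2,4,6-trihydroxy-3-[(2S)-2-methylbutanoyl]-5-(3-methylbut-2-en-1-yl)phenyl}methyl)-2H-pyran-2-one, via Mannich base 12 (not isolated), via pyrone methide 13 (not isolated)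
Conditions: 11, CH2=NMe2+ I- (1.0 equiv), CHCl3, rt; then 6 (1.5 equiv), 50 °C; dilute acid work-up
Reagents that add atoms: Eschenmoser's salt (N,N-dimethylmethyleneiminium iodide), C=[N+](C)C.[I-]
Why: A Mannich reaction at C3' followed by loss of dimethylamine gives the Michael acceptor 13, which the only free ring carbon of 6 captures in a Friedel-Crafts-type conjugate addition, a three-component methylene coupling established for prenylated acylphloroglucinol/4-hydroxypyrone pairs and steered to the mixed product by consuming all of 11 before an excess of 6 is added.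

Step 7
Reactants: 14 prenylated acylphloroglucinol-CH2-pyrone
Product: 16 3-({(2S)-4,6-dihydroxy-2-(2-hydroxypropan-2-yl)-7-[(2S)-2-methylbutanoyl]-2,3-dihydro-1-benzofuran-5-yl}methyl)-6-ethyl-4-hydroxy-5-methyl-2H-pyran-2-one, via (R)-epoxide 15 (not isolated)
Conditions: evolved marmesin-synthase-type cytochrome P450 + NADPH-cytochrome P450 reductase (yeast microsomes), air (O2), NADP+ (cat.), D-glucose, glucose dehydrogenase, catalase, KH2PO4/K2HPO4 buffer pH 7.4, 2% DMSO, 30 °C; then pH 3, EtOAc
Reagents that add atoms: dioxygen, O=O
Why: Proposed new method: the haem, fed with two electrons from NADPH through the reductase, splits O2 into water and a ferryl-oxo species (tetravalent iron, porphyrin radical cation) that should pass its oxygen atom to whichever face of the C2=CMe2 bond the pocket turns toward the iron, giving (R)-epoxide 15, after which a basic residue takes the proton of C7a-OH and the phenoxide displaces the epoxide oxygen from C2 from the rear, so that the oxygen from O2 ends as the tertiary alcohol. The closest known reaction type is the P450 cyclisation of ortho-prenylphenols of the coumarin series (demethylsuberosin to (S)-marmesin); an acylphloroglucinol has not been shown as a substrate, so homologue screening and directed evolution with an LC-MS assay for the product 16 mass units heavier belong to this step. Ring B closes in the 5-exo-tet mode with formation of O1-C2. The (S) configuration at C2 is controlled by the enzyme alone, through the face it epoxidises and the inversion in the opening, and the distant side-chain centre has no say. Needed are site selectivity between the two flanking phenols (C7a-OH, not C4-OH), opening at C2 rather than at the tertiary carbon, facial selectivity at the alkene, and chemoselectivity against oxidation of ring A and of the bridge CH2. The substrate itself secures the 5-exo opening, since a phenoxide under non-acidic conditions attacks the less substituted epoxide carbon, and it offers two unlike edges for recognition (C7a-OH beside the compact acyl carbonyl, C4-OH hydrogen-bonded to the bulky pyrone arm that is anionic at pH 7.4), but the choice of phenol and of face has to be enforced by the pocket.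

Step 8
Reactants: 16 (2S)-carbinol
Product: 17 triacetate of 16 (acetates on C4-O and C6-O and on the pyrone C4'-O; tertiary OH free)
Conditions: Ac2O, pyridine, rt
Reagents that add atoms: acetic anhydride, CC(=O)OC(C)=O
Why: Acetylation in pyridine without DMAP should esterify the two phenols and the pyrone enol but not the hindered tertiary alcohol, and O-to-C acyl migration on the pyrone is blocked because C3' is substituted.

Step 9
Reactants: 17 triacetate of 16
Product: 19 triacetate of the target ((2S)-2-isopropenyl compound), via sulfamate ester 18 (not isolated)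
Conditions: Burgess reagent (3 equiv), toluene, 70 °C
Reagents that add atoms: none
Why: In the Burgess dehydration the tertiary alcohol forms sulfamate 18, which undergoes a syn elimination with much carbocation character, and one of the six methyl hydrogens should be lost rather than the single C2-H, whose bond is a poor donor next to O1 and whose loss would give a crowded tetrasubstituted enol ether, in line with known dehydrations of 2-(2-hydroxypropan-2-yl)-2,3-dihydrobenzofurans, while C2 itself is not touched.

Step 10
Reactants: 19 triacetate of the target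
Product: 20 3-({(2S)-4,6-dihydroxy-7-[(2S)-2-methylbutanoyl]-2-(prop-1-en-2-yl)-2,3-dihydro-1-benzofuran-5-yl}methyl)-6-ethyl-4-hydroxy-5-methyl-2H-pyran-2-one (target)
Conditions: K2CO3 (4 equiv), MeOH, 0 °C; then 1 M HCl to pH 3
Reagents that add atoms: none
Why: Base-mediated methanolysis (transesterification) of aryl and enol acetates is fast at 0 °C, and each hydroxyl group set free is deprotonated at once, which makes the ketone and the pyrone poor electrophiles and poor carbon acids, so both stereocentres, the methylene bridge and the isopropenyl group should survive.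

Compound list
1 | (S)-2-methylbutanoic acid | CC[C@H](C)C(=O)O | starting material
2 | (S)-2-methylbutanoyl chloride | CC[C@H](C)C(=O)Cl | intermediate
3 | phloroglucinol | Oc1cc(O)cc(O)c1 | starting material
4 | (S)-2-methyl-1-(2,4,6-trihydroxyphenyl)butan-1-one | CC[C@H](C)C(=O)c1c(O)cc(O)cc1O | intermediate
5 | prenyl bromide | CC(C)=CCBr | starting material
6 | (S)-2-methyl-1-[2,4,6-trihydroxy-3-(3-methylbut-2-en-1-yl)phenyl]butan-1-one | CC[C@H](C)C(=O)c1c(O)cc(O)c(CC=C(C)C)c1O | intermediate
7 | pentan-3-one | CCC(=O)CC | starting material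
8 | 3-(trimethylsilyloxy)pent-2-ene (E/Z mixture) | CC=C(CC)O[Si](C)(C)C | intermediate
9 | malonyl dichloride | O=C(Cl)CC(=O)Cl | starting material
10 | 4-methyl-3,5-dioxoheptanoyl chloride (not isolated) | CCC(=O)C(C)C(=O)CC(=O)Cl | intermediate
11 | 6-ethyl-4-hydroxy-5-methyl-2H-pyran-2-one | CCc1oc(=O)cc(O)c1C | intermediate
12 | 3-[(dimethylamino)methyl]-6-ethyl-4-hydroxy-5-methyl-2H-pyran-2-one (not isolated) | CCc1oc(=O)c(CN(C)C)c(O)c1C | intermediate
13 | 6-ethyl-5-methyl-3-methylidene-2H-pyran-2,4(3H)-dione (not isolated) | CCC1=C(C)C(=O)C(=C)C(=O)O1 | intermediate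
14 | 6-ethyl-4-hydroxy-5-methyl-3-({2,4,6-trihydroxy-3-[(2S)-2-methylbutanoyl]-5-(3-methylbut-2-en-1-yl)phenyl}methyl)-2H-pyran-2-one | CC(C)=CCc1c(O)c(Cc2c(O)c(C)c(CC)oc2=O)c(O)c(C(=O)[C@@H](C)CC)c1O | intermediate
15 | (R)-epoxide of 14, with a [(2R)-3,3-dimethyloxiran-2-yl]methyl group in place of prenyl (not isolated) | CC1(C)O[C@@H]1Cc2c(O)c(Cc3c(O)c(C)c(CC)oc3=O)c(O)c(C(=O)[C@@H](C)CC)c2O | intermediate
16 | 3-({(2S)-4,6-dihydroxy-2-(2-hydroxypropan-2-yl)-7-[(2S)-2-methylbutanoyl]-2,3-dihydro-1-benzofuran-5-yl}methyl)-6-ethyl-4-hydroxy-5-methyl-2H-pyran-2-one | CC(C)(O)[C@@H]1Cc2c(O)c(Cc3c(O)c(C)c(CC)oc3=O)c(O)c(C(=O)[C@@H](C)CC)c2O1 | intermediate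
17 | C4,C6,C4'-tri-O-acetate of 16, tertiary OH free | CC(C)(O)[C@@H]1Cc2c(OC(C)=O)c(Cc3c(OC(C)=O)c(C)c(CC)oc3=O)c(OC(C)=O)c(C(=O)[C@@H](C)CC)c2O1 | intermediate
18 | tertiary N-(methoxycarbonyl)sulfamate of 17, drawn in the N-H form (not isolated) | COC(=O)NS(=O)(=O)OC(C)(C)[C@@H]1Cc2c(OC(C)=O)c(Cc3c(OC(C)=O)c(C)c(CC)oc3=O)c(OC(C)=O)c(C(=O)[C@@H](C)CC)c2O1 | intermediate
19 | C4,C6,C4'-tri-O-acetate of the target | C=C(C)[C@@H]1Cc2c(OC(C)=O)c(Cc3c(OC(C)=O)c(C)c(CC)oc3=O)c(OC(C)=O)c(C(=O)[C@@H](C)CC)c2O1 | intermediate
20 | 3-({(2S)-4,6-dihydroxy-7-[(2S)-2-methylbutanoyl]-2-(prop-1-en-2-yl)-2,3-dihydro-1-benzofuran-5-yl}methyl)-6-ethyl-4-hydroxy-5-methyl-2H-pyran-2-one | C=C(C)[C@@H]1Cc2c(O)c(Cc3c(O)c(C)c(CC)oc3=O)c(O)c(C(=O)[C@@H](C)CC)c2O1 | target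

Total step count: 10. Longest linear sequence: 8 (steps 1, 2, 3, 6, 7, 8, 9, 10).

Steps most likely to fail

**Step 7.**
- What may go wrong:
  - No turnover, because the hexasubstituted, anionic substrate does not enter the pocket.
  - Uncoupled reduction of O2, with oxidative degradation of ring A.
  - Escape of the epoxide from the pocket, followed by unselective opening through the C4 phenol or at the tertiary carbon.
- Fallback (known chemistry): ring B is closed chemically before the pyrone is attached, at a stage where the two flanking phenols can be told apart. It sets out from 6.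
  - MOMCl (2.2 equiv) and iPr2NEt in CH2Cl2 should etherify the two less hindered phenols. The chelated phenol between acyl and prenyl stays free, giving bis-MOM ether F1. MOM is chosen because it withstands the basic epoxidation buffer.
  - Ac2O, Et3N and DMAP mask the remaining phenol as aryl acetate F2.
  - Shi epoxidation should give (R)-epoxide F3. The conditions are the D-fructose-derived ketone 1,2:4,5-di-O-isopropylidene-beta-D-erythro-2,3-hexodiulo-2,6-pyranose, KHSO5 (as 2KHSO5·KHSO4·K2SO4), K2CO3 buffer, MeCN/dimethoxymethane/H2O, 0 °C.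
  - K2CO3 in MeOH cleaves the acetate, and the phenoxide opens the epoxide 5-exo-tet with inversion to bis-MOM (2S)-carbinol F4.
  - HCl in MeOH gives dihydroxy carbinol F5.
  - F5, whose only free ring carbon is C5, is joined to 11 with Eschenmoser's salt as in step 6. The fallback comes back to the route at 16.

**Step 9.**
- What may go wrong:
  - Elimination toward C2, followed by aromatisation of ring B.
  - Loss of the acetyl group from the pyrone enol ester under the warm, mildly basic conditions, and quenching of the reagent by the hydroxyl group so exposed.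
- Fallback: the isopropenyl group is made in the ring closure itself by a palladium-catalysed asymmetric allylic etherification, so no carbinol has to be dehydrated. It sets out from 6.
  - TBSCl (2.2 equiv) and imidazole in DMF give bis-silyl ether F6, with the chelated phenol free.
  - SeO2 (cat.) and t-BuOOH in CH2Cl2, then NaBH4, oxidise the (E)-methyl group to (E)-allylic alcohol F7.
  - ClCO2Me (1 equiv) and pyridine at 0 °C give allylic methyl carbonate F8.
  - Pd2(dba)3·CHCl3 (zerovalent palladium), the (S,S)-DACH-phenyl Trost ligand and AcOH in CH2Cl2 should close ring B to silylated (2S)-isopropenyl dihydrobenzofuran F9. The ligand antipode is to be confirmed on a model; (S,S) is the one expected to lead to 2S.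
  - TBAF/AcOH in THF gives dihydroxy isopropenyl dihydrobenzofuran F10.
  - F10 is joined at C5 to 11 with Eschenmoser's salt as in step 6. The fallback comes back to the route at 20.

**Step 6.**
- What may go wrong: capture of the methide by a second pyrone, or amine-promoted retro-Michael exchange of the bridge. Both processes lead to symmetric dimers.
- Fallback: the roles are reversed and the electrophile is stored in an isolable form on ring A. It sets out from 6.
  - A Mannich reaction with aqueous formaldehyde and dimethylamine in EtOH gives benzylic amine F11.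
  - Heating F11 with 11 in dioxane (if needed after quaternisation with MeI) releases an ortho-quinone methide of ring A.
  - Only C3' of the pyrone is on hand to capture this methide. The fallback comes back to the route at 14.

Further compounds
F1 | step 7 | (S)-1-[2-hydroxy-4,6-bis(methoxymethoxy)-3-(3-methylbut-2-en-1-yl)phenyl]-2-methylbutan-1-one | CC[C@H](C)C(=O)c1c(OCOC)cc(OCOC)c(CC=C(C)C)c1O
F2 | step 7 | 3,5-bis(methoxymethoxy)-2-[(2S)-2-methylbutanoyl]-6-(3-methylbut-2-en-1-yl)phenyl acetate | CC[C@H](C)C(=O)c1c(OCOC)cc(OCOC)c(CC=C(C)C)c1OC(C)=O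
F3 | step 7 | 6-{[(2R)-3,3-dimethyloxiran-2-yl]methyl}-3,5-bis(methoxymethoxy)-2-[(2S)-2-methylbutanoyl]phenyl acetate | CC[C@H](C)C(=O)c1c(OCOC)cc(OCOC)c(C[C@H]2OC2(C)C)c1OC(C)=O
F4 | step 7 | (2S)-1-[(2S)-2-(2-hydroxypropan-2-yl)-4,6-bis(methoxymethoxy)-2,3-dihydro-1-benzofuran-7-yl]-2-methylbutan-1-one | CC(C)(O)[C@@H]1Cc2c(OCOC)cc(OCOC)c(C(=O)[C@@H](C)CC)c2O1
F5 | step 7 | (2S)-1-[(2S)-4,6-dihydroxy-2-(2-hydroxypropan-2-yl)-2,3-dihydro-1-benzofuran-7-yl]-2-methylbutan-1-one | CC(C)(O)[C@@H]1Cc2c(O)cc(O)c(C(=O)[C@@H](C)CC)c2O1
F6 | step 9 | (S)-1-[4,6-bis(tert-butyldimethylsilyloxy)-2-hydroxy-3-(3-methylbut-2-en-1-yl)phenyl]-2-methylbutan-1-one | CC[C@H](C)C(=O)c1c(O[Si](C)(C)C(C)(C)C)cc(O[Si](C)(C)C(C)(C)C)c(CC=C(C)C)c1O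
F7 | step 9 | (S)-1-{4,6-bis(tert-butyldimethylsilyloxy)-2-hydroxy-3-[(2E)-4-hydroxy-3-methylbut-2-en-1-yl]phenyl}-2-methylbutan-1-one | CC[C@H](C)C(=O)c1c(O[Si](C)(C)C(C)(C)C)cc(O[Si](C)(C)C(C)(C)C)c(C/C=C(\C)CO)c1O
F8 | step 9 | methyl carbonate of the allylic alcohol F7 | CC[C@H](C)C(=O)c1c(O[Si](C)(C)C(C)(C)C)cc(O[Si](C)(C)C(C)(C)C)c(C/C=C(\C)COC(=O)OC)c1O
F9 | step 9 | (2S)-1-[(2S)-4,6-bis(tert-butyldimethylsilyloxy)-2-(prop-1-en-2-yl)-2,3-dihydro-1-benzofuran-7-yl]-2-methylbutan-1-one | C=C(C)[C@@H]1Cc2c(O[Si](C)(C)C(C)(C)C)cc(O[Si](C)(C)C(C)(C)C)c(C(=O)[C@@H](C)CC)c2O1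
F10 | step 9 | (2S)-1-[(2S)-4,6-dihydroxy-2-(prop-1-en-2-yl)-2,3-dihydro-1-benzofuran-7-yl]-2-methylbutan-1-one | C=C(C)[C@@H]1Cc2c(O)cc(O)c(C(=O)[C@@H](C)CC)c2O1
F11 | step 6 | (S)-1-{3-[(dimethylamino)methyl]-2,4,6-trihydroxy-5-(3-methylbut-2-en-1-yl)phenyl}-2-methylbutan-1-one | CC[C@H](C)C(=O)c1c(O)c(CN(C)C)c(O)c(CC=C(C)C)c1O
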